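**Retrosynthetic overview**

- Target ⇒ PMB removal; C9–C10 bond by nickel-catalysed, CrCl2-mediated Nozaki–Hiyama–Kishi closure of the seven-membered ring (formed last), the new alkoxide trapped as the acetate.
- ⇒ α-methylene lactone by palladium-catalysed cyclocarbonylation of a 6-hydroxy-7-ethynyl intermediate; C8 ester by selective acylation of a 6,8-diol.
- ⇒ key C6–C7 bond: palladium-catalysed, InI-mediated umpolung coupling of a bicyclic aldehyde (fragment A) with a cis-ethynyl epoxide (fragment B).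
- Fragment A: cis-2,3-disubstituted cyclopentanone (asymmetric hydrogenation) → alkoxymethyl addition and lactonisation → lactone to enol ether. Fragment B: Sonogashira coupling, then Sharpless epoxidation.
- Ring order: cyclopentane (bought) → bridged dihydropyran → butyrolactone → cycloheptane.

Convention: skeleton carbons carry guaianolide locants (C1–C15); α/β refer to the usual guaianolide drawing (β toward the viewer). SMILES are authoritative for configuration.

**Fragment A**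

Step 1
Reactants: 1 2-(hydroxymethyl)cyclopent-2-en-1-one
Product: 2 2-{[(triethylsilyl)oxy]methyl}cyclopent-2-en-1-one
Conditions: Et3SiCl, imidazole, CH2Cl2, 0 °C
Reagents that add atoms: chlorotriethylsilane, CC[Si](Cl)(CC)CC
Why: Standard imidazole-mediated silylation of the primary allylic alcohol; TES is chosen because a primary TES ether can later be oxidised directly to the aldehyde.

Step 2
Reactants: 2 2-{[(triethylsilyl)oxy]methyl}cyclopent-2-en-1-one; 3 methyl acetate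
Product: 4 methyl 2-(1-hydroxy-2-{[(triethylsilyl)oxy]methyl}cyclopent-2-en-1-yl)acetate (racemic)
Conditions: LiN(i-Pr)2, THF, −78 °C; then 2; AcOH quench at −78 °C
Reagents that add atoms: none
Why: Kinetic 1,2-addition of the lithium ester enolate to the enone carbonyl (aldol-type addition); the new carbinol centre is erased in step 3.

Step 3
Reactants: 4 methyl 2-(1-hydroxy-2-{[(triethylsilyl)oxy]methyl}cyclopent-2-en-1-yl)acetate
Product: 5 methyl 2-(3-oxo-2-{[(triethylsilyl)oxy]methyl}cyclopent-1-en-1-yl)acetate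
Conditions: IBX, DMSO, 55 °C
Reagents that add atoms: none
Why: Oxidative 1,3-transposition of the tertiary allylic alcohol (Dauben–Babler-type rearrangement, IBX variant so the silyl ether survives) places the acetate arm on the β-carbon of a tetrasubstituted enone.

Step 4
Reactants: 5 methyl 2-(3-oxo-2-{[(triethylsilyl)oxy]methyl}cyclopent-1-en-1-yl)acetate
Product: 6 methyl 2-[(1S,2S)-3-oxo-2-{[(triethylsilyl)oxy]methyl}cyclopentyl]acetate (cis)
Conditions: H2 (90 bar), [RuH(C8H10)((S,S)-Me-DuPhos)]BF4 (1 mol %; C8H10 = cycloocta-1,3,5-triene), CH2Cl2, 25 °C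
Reagents that add atoms: none
Why: Ester-directed asymmetric hydrogenation of a 2,3-disubstituted cyclopentenone (the cis-dihydrojasmonate-type hydrogenation) adds both hydrogens to one face, so C1 and C5 are set together and cis; the (S,S)-ligand is assigned by analogy and must be confirmed on the first run.

Step 5
Reactants: 6 methyl 2-[(1S,2S)-3-oxo-2-{[(triethylsilyl)oxy]methyl}cyclopentyl]acetate
Product: 8 (1S,5S,8S)-1-{[(4-methoxybenzyl)oxy]methyl}-8-{[(triethylsilyl)oxy]methyl}-2-oxabicyclo[3.2.1]octan-3-one, via hydroxy ester 7 (not isolated)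
Conditions: Bu3SnCH2OPMB (literature reagent), n-BuLi, THF, −78 °C; CeCl3, −78 °C; then 6, −78 → 25 °C
Reagents that add atoms: tributyl{[(4-methoxybenzyl)oxy]methyl}stannane, CCCC[Sn](CCCC)(CCCC)COCc1ccc(OC)cc1
Why: The low-basicity organocerium form of the Still alkoxymethyl anion adds to the ketone from the α-face, opposite the two cis β-substituents and without epimerising C5, which sets C4 with its oxygen β; the cis alkoxide then closes onto the methyl ester to give the bridged δ-lactone.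

Step 6
Reactants: 8 (1S,5S,8S)-1-{[(4-methoxybenzyl)oxy]methyl}-8-{[(triethylsilyl)oxy]methyl}-2-oxabicyclo[3.2.1]octan-3-one
Product: 10 (1S,5S,8S)-1-{[(4-methoxybenzyl)oxy]methyl}-8-{[(triethylsilyl)oxy]methyl}-2-oxabicyclo[3.2.1]oct-3-ene, via lactol 9 (not isolated)
Conditions: i-Bu2AlH, CH2Cl2, −78 °C; aqueous work-up; crude lactol: MsCl, Et3N, CH2Cl2, −20 → 25 °C
Reagents that add atoms: none
Why: Partial lactone reduction and mesylate-mediated dehydration (the 2-deoxy-lactol to glycal conversion) give the cyclic enol ether; the only β-hydrogen is on C10, so no regio-isomer is possible and no stereocentre is touched.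

Step 7
Reactants: 10 (1S,5S,8S)-1-{[(4-methoxybenzyl)oxy]methyl}-8-{[(triethylsilyl)oxy]methyl}-2-oxabicyclo[3.2.1]oct-3-ene
Product: 11 (1S,5S,8R)-1-{[(4-methoxybenzyl)oxy]methyl}-2-oxabicyclo[3.2.1]oct-3-ene-8-carbaldehyde (formyl group syn to the O2–C3=C4 bridge)
Conditions: (COCl)2, DMSO, CH2Cl2, −78 → −40 °C; Et3N, −78 °C
Reagents that add atoms: none
Why: Swern conditions oxidise a primary triethylsilyl ether directly to the aldehyde (the chlorosulfonium ion cleaves the Si–O bond) and leave the PMB ether and enol ether alone; the formyl group stays syn to the enol ether bridge, which is also the expected thermodynamic epimer.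

**Fragment B**

Step 8
Reactants: 12 ethyl prop-2-ynoate
Product: 13 ethyl (Z)-3-iodoprop-2-enoate
Conditions: NaI, AcOH, 70 °C
Reagents that add atoms: sodium iodide, [Na+].[I-]
Why: Conjugate hydroiodination of the ynoate is anti and gives the (Z)-iodoacrylate.

Step 9
Reactants: 13 ethyl (Z)-3-iodoprop-2-enoate
Product: 14 (Z)-3-iodoprop-2-en-1-ol
Conditions: i-Bu2AlH (2.2 equiv), CH2Cl2, −78 °C
Reagents that add atoms: none
Why: 1,2-Reduction of the ester by the aluminium hydride gives the allylic alcohol with the (Z)-geometry retained.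

Step 10
Reactants: 14 (Z)-3-iodoprop-2-en-1-ol; 15 ethynyltrimethylsilane
Product: 16 (Z)-5-(trimethylsilyl)pent-2-en-4-yn-1-ol
Conditions: Pd(PPh3)2Cl2 (2 mol %), CuI (4 mol %), i-Pr2NH, THF, 25 °C
Reagents that add atoms: none
Why: Sonogashira coupling of the vinyl iodide proceeds with retention of olefin geometry.

Step 11
Reactants: 16 (Z)-5-(trimethylsilyl)pent-2-en-4-yn-1-ol
Product: 17 (Z)-pent-2-en-4-yn-1-ol
Conditions: K2CO3 (cat.), MeOH, 0 °C
Reagents that add atoms: none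
Why: Base-catalysed methanolysis of the alkynyl C–Si bond frees the terminal alkyne.

Step 12
Reactants: 17 (Z)-pent-2-en-4-yn-1-ol
Product: 18 [(2R,3S)-3-ethynyloxiran-2-yl]methanol
Conditions: Ti(Oi-Pr)4 (20 mol %), D-(−)-diisopropyl tartrate (24 mol %), t-BuOOH, 4 Å sieves, CH2Cl2, −20 °C
Reagents that add atoms: tert-butyl hydroperoxide, CC(C)(C)OO
Why: Sharpless asymmetric epoxidation with the D-(−)-tartrate gives the (2R,3S)-cis-epoxide from a (Z)-allylic alcohol (about 90% ee expected, upgraded later because the diastereomers formed in step 15 are separable).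

Step 13
Reactants: 18 [(2R,3S)-3-ethynyloxiran-2-yl]methanol
Product: 19 triethyl{[(2R,3S)-3-ethynyloxiran-2-yl]methoxy}silane
Conditions: Et3SiCl, imidazole, CH2Cl2, 0 °C
Reagents that add atoms: chlorotriethylsilane, CC[Si](Cl)(CC)CC
Why: Silylation of the primary alcohol; the TES ether is later oxidised directly to the C9 aldehyde.

**Acyl donor**

Step 14
Reactants: 20 (S)-2-methylbutanoic acid (two molecules are consumed per molecule of product)
Product: 21 (S)-2-methylbutanoic anhydride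
Conditions: DCC (0.5 equiv per acid), CH2Cl2, 0 → 25 °C; filter off the urea
Reagents that add atoms: (S)-2-methylbutanoic acid (second molecule of 20), CC[C@H](C)C(=O)O
Why: Carbodiimide dehydration: one acid molecule is activated as its O-acylisourea and acylates the carboxyl oxygen of a second molecule, which gives the symmetric anhydride and the urea without touching either α-stereocentre.

**Union and endgame**

Step 15
Reactants: 11 (1S,5S,8R)-1-{[(4-methoxybenzyl)oxy]methyl}-2-oxabicyclo[3.2.1]oct-3-ene-8-carbaldehyde; 19 triethyl{[(2R,3S)-3-ethynyloxiran-2-yl]methoxy}silane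
Product: 22 (1S,2S,3S)-2-ethynyl-1-[(1S,5S,8S)-1-{[(4-methoxybenzyl)oxy]methyl}-2-oxabicyclo[3.2.1]oct-3-en-8-yl]-4-[(triethylsilyl)oxy]butane-1,3-diol
Conditions: Pd(dppf)Cl2 (5 mol %), InI (1.5 equiv), THF/DMPU 3:1, 0 → 25 °C
Reagents that add atoms: none
Why: Proposed new method: zerovalent palladium (formed from Pd(dppf)Cl2 and InI) opens the alkynyl oxirane by anti SN2′ attack to an allenylpalladium alkoxide, oxidative transmetalation with monovalent indium gives an allenylindium species, and this adds to aldehyde 11 through a six-membered cyclic SE2′ transition state, so the C6–C7 bond forms with net inversion at C7, the 6,7-anti relationship and an untouched C8; the closest known reactions are the Marshall-type palladium/InI propargylation with propargylic mesylates and the palladium/InI umpolung of vinyl oxiranes.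

Step 16
Reactants: 22 (1S,2S,3S)-2-ethynyl-1-[(1S,5S,8S)-1-{[(4-methoxybenzyl)oxy]methyl}-2-oxabicyclo[3.2.1]oct-3-en-8-yl]-4-[(triethylsilyl)oxy]butane-1,3-diol; 21 (S)-2-methylbutanoic anhydride
Product: 23 (2S,3S,4S)-3-ethynyl-4-hydroxy-4-[(1S,5S,8S)-1-{[(4-methoxybenzyl)oxy]methyl}-2-oxabicyclo[3.2.1]oct-3-en-8-yl]-1-[(triethylsilyl)oxy]butan-2-yl (2S)-2-methylbutanoate
Conditions: 21 (1.1 equiv), DMAP (10 mol %), Et3N, CH2Cl2, −40 → −20 °C
Reagents that add atoms: none
Why: The C8 hydroxyl, flanked by a CH2OTES group, is much less hindered than the C6 hydroxyl next to the bicyclic bridge carbon, so DMAP-catalysed acyl transfer from the bulky α-branched anhydride at low temperature is selective for O8.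

Step 17
Reactants: 23 (2S,3S,4S)-3-ethynyl-4-hydroxy-4-[(1S,5S,8S)-1-{[(4-methoxybenzyl)oxy]methyl}-2-oxabicyclo[3.2.1]oct-3-en-8-yl]-1-[(triethylsilyl)oxy]butan-2-yl (2S)-2-methylbutanoate
Product: 24 (1S)-1-[(2S,3S)-2-[(1S,5S,8S)-1-{[(4-methoxybenzyl)oxy]methyl}-2-oxabicyclo[3.2.1]oct-3-en-8-yl]-4-methylidene-5-oxooxolan-3-yl]-2-[(triethylsilyl)oxy]ethyl (2S)-2-methylbutanoate
Conditions: PdI2 (5 mol %), PBu3 (10 mol %), CO (3 atm), MeCN, 50 °C
Reagents that add atoms: carbon monoxide, [C-]#[O+]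
Why: Palladium-catalysed cyclocarbonylation of the homopropargylic alcohol (alkoxycarbonyl-palladium formation, syn insertion of the alkyne, protonolysis) gives the α-methylene-γ-butyrolactone; its trans H6/H7 relationship comes from step 15.

Step 18
Reactants: 24 (1S)-1-[(2S,3S)-2-[(1S,5S,8S)-1-{[(4-methoxybenzyl)oxy]methyl}-2-oxabicyclo[3.2.1]oct-3-en-8-yl]-4-methylidene-5-oxooxolan-3-yl]-2-[(triethylsilyl)oxy]ethyl (2S)-2-methylbutanoate
Product: 25 (1S)-1-[(2S,3S)-2-[(1S,5R,8S)-4-iodo-1-{[(4-methoxybenzyl)oxy]methyl}-2-oxabicyclo[3.2.1]oct-3-en-8-yl]-4-methylidene-5-oxooxolan-3-yl]-2-[(triethylsilyl)oxy]ethyl (2S)-2-methylbutanoate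
Conditions: NIS, AgNO3 (20 mol %), MeCN, 50 °C, dark
Reagents that add atoms: N-iodosuccinimide, O=C1CCC(=O)N1I
Why: Electrophilic iodination of the enol ether β-carbon and loss of the C10 proton (the glycal to 2-iodoglycal reaction); the enol ether is far more nucleophilic than the acrylate or the anisyl ring.

Step 19
Reactants: 25 (1S)-1-[(2S,3S)-2-[(1S,5R,8S)-4-iodo-1-{[(4-methoxybenzyl)oxy]methyl}-2-oxabicyclo[3.2.1]oct-3-en-8-yl]-4-methylidene-5-oxooxolan-3-yl]-2-[(triethylsilyl)oxy]ethyl (2S)-2-methylbutanoate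
Product: 26 (1S)-1-[(2S,3S)-2-[(1S,5R,8S)-4-iodo-1-{[(4-methoxybenzyl)oxy]methyl}-2-oxabicyclo[3.2.1]oct-3-en-8-yl]-4-methylidene-5-oxooxolan-3-yl]-2-oxoethyl (2S)-2-methylbutanoate
Conditions: (COCl)2, DMSO, CH2Cl2, −78 → −40 °C; Et3N, −78 °C; used crude
Reagents that add atoms: none
Why: Direct Swern oxidation of the primary TES ether gives the C9 aldehyde; the cold, brief base treatment protects the α-acyloxy centre C8.

Step 20
Reactants: 26 (1S)-1-[(2S,3S)-2-[(1S,5R,8S)-4-iodo-1-{[(4-methoxybenzyl)oxy]methyl}-2-oxabicyclo[3.2.1]oct-3-en-8-yl]-4-methylidene-5-oxooxolan-3-yl]-2-oxoethyl (2S)-2-methylbutanoate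
Product: 28 (1αH,5αH,6βH,7αH)-9α-acetoxy-15-[(4-methoxybenzyl)oxy]-8β-[(2S)-2-methylbutanoyloxy]-4β,14-epoxyguaia-10(14),11(13)-dien-12,6α-olide, via 9α-alcohol 27 (not isolated)
Conditions: CrCl2 (6 equiv), NiCl2 (5 mol %), DMSO/THF 1:1 (2 mM), 25 °C; then Ac2O, DMAP, pyridine, 0 °C
Reagents that add atoms: acetic anhydride, CC(=O)OC(C)=O
Why: Nozaki–Hiyama–Kishi reaction: zerovalent nickel inserts into the C10–I bond, transmetalation to chromium gives an alkenylchromium that adds to the C9 aldehyde and closes the seven-membered ring; the 8β-acyloxy group is held pseudo-axial by the trans-fused lactone and the aldehyde reacts through the dipole-minimised rotamer (C=O anti to C8–O), which places the new oxygen α and trans to O8, and trapping the chromium alkoxide with Ac2O prevents 8→9 acyl migration.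

Step 21
Reactants: 28 (1αH,5αH,6βH,7αH)-9α-acetoxy-15-[(4-methoxybenzyl)oxy]-8β-[(2S)-2-methylbutanoyloxy]-4β,14-epoxyguaia-10(14),11(13)-dien-12,6α-olide
Product: 29 (1αH,5αH,6βH,7αH)-9α-acetoxy-15-hydroxy-8β-[(2S)-2-methylbutanoyloxy]-4β,14-epoxyguaia-10(14),11(13)-dien-12,6α-olide (CNP0013863.2)
Conditions: DDQ (1.3 equiv), CH2Cl2/aqueous NaH2PO4–Na2HPO4 buffer (pH 7), 0 °C
Reagents that add atoms: none
Why: Buffered oxidative cleavage of the PMB ether by DDQ (single-electron oxidation, then hydrolysis of the hemiacetal) leaves the esters, the α-methylene lactone and the enol ether untouched and gives the target.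

**Compound list**

1 | 2-(hydroxymethyl)cyclopent-2-en-1-one | O=C1CCC=C1CO | starting material
2 | 2-{[(triethylsilyl)oxy]methyl}cyclopent-2-en-1-one | O=C1CCC=C1CO[Si](CC)(CC)CC | intermediate
3 | methyl acetate | COC(C)=O | starting material
4 | methyl 2-(1-hydroxy-2-{[(triethylsilyl)oxy]methyl}cyclopent-2-en-1-yl)acetate (racemic) | COC(=O)CC1(O)CCC=C1CO[Si](CC)(CC)CC | intermediate
5 | methyl 2-(3-oxo-2-{[(triethylsilyl)oxy]methyl}cyclopent-1-en-1-yl)acetate | COC(=O)CC1=C(CO[Si](CC)(CC)CC)C(=O)CC1 | intermediate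
6 | methyl 2-[(1S,2S)-3-oxo-2-{[(triethylsilyl)oxy]methyl}cyclopentyl]acetate | COC(=O)C[C@@H]1CCC(=O)[C@@H]1CO[Si](CC)(CC)CC | intermediate
7 | methyl 2-[(1S,2S,3S)-3-hydroxy-3-{[(4-methoxybenzyl)oxy]methyl}-2-{[(triethylsilyl)oxy]methyl}cyclopentyl]acetate (OH, CH2OTES and CH2CO2Me all cis) | COC(=O)C[C@@H]1CC[C@@](O)(COCc2ccc(OC)cc2)[C@@H]1CO[Si](CC)(CC)CC | intermediate
8 | (1S,5S,8S)-1-{[(4-methoxybenzyl)oxy]methyl}-8-{[(triethylsilyl)oxy]methyl}-2-oxabicyclo[3.2.1]octan-3-one | C1C(=O)O[C@@]3(COCc2ccc(OC)cc2)CC[C@@H]1[C@H]3CO[Si](CC)(CC)CC | intermediate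
9 | (1S,5S,8S)-1-{[(4-methoxybenzyl)oxy]methyl}-8-{[(triethylsilyl)oxy]methyl}-2-oxabicyclo[3.2.1]octan-3-ol (both anomers) | C1C(O)O[C@@]3(COCc2ccc(OC)cc2)CC[C@@H]1[C@H]3CO[Si](CC)(CC)CC | intermediate
10 | (1S,5S,8S)-1-{[(4-methoxybenzyl)oxy]methyl}-8-{[(triethylsilyl)oxy]methyl}-2-oxabicyclo[3.2.1]oct-3-ene | C1=CO[C@@]3(COCc2ccc(OC)cc2)CC[C@@H]1[C@H]3CO[Si](CC)(CC)CC | intermediate
11 | (1S,5S,8R)-1-{[(4-methoxybenzyl)oxy]methyl}-2-oxabicyclo[3.2.1]oct-3-ene-8-carbaldehyde | C1=CO[C@@]3(COCc2ccc(OC)cc2)CC[C@@H]1[C@H]3C=O | intermediate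
12 | ethyl prop-2-ynoate | CCOC(=O)C#C | starting material
13 | ethyl (Z)-3-iodoprop-2-enoate | CCOC(=O)/C=C\I | intermediate
14 | (Z)-3-iodoprop-2-en-1-ol | OC/C=C\I | intermediate
15 | ethynyltrimethylsilane | C#C[Si](C)(C)C | starting material
16 | (Z)-5-(trimethylsilyl)pent-2-en-4-yn-1-ol | OC/C=C\C#C[Si](C)(C)C | intermediate
17 | (Z)-pent-2-en-4-yn-1-ol | OC/C=C\C#C | intermediate
18 | [(2R,3S)-3-ethynyloxiran-2-yl]methanol | C#C[C@@H]1O[C@@H]1CO | intermediate
19 | triethyl{[(2R,3S)-3-ethynyloxiran-2-yl]methoxy}silane | C#C[C@@H]1O[C@@H]1CO[Si](CC)(CC)CC | intermediate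
20 | (S)-2-methylbutanoic acid | CC[C@H](C)C(=O)O | starting material
21 | (S)-2-methylbutanoic anhydride | CC[C@H](C)C(=O)OC(=O)[C@@H](C)CC | intermediate
22 | (1S,2S,3S)-2-ethynyl-1-[(1S,5S,8S)-1-{[(4-methoxybenzyl)oxy]methyl}-2-oxabicyclo[3.2.1]oct-3-en-8-yl]-4-[(triethylsilyl)oxy]butane-1,3-diol | O[C@@H]([C@H](C#C)[C@H](O)CO[Si](CC)(CC)CC)[C@@H]1[C@H]2CC[C@]1(COCc3ccc(OC)cc3)OC=C2 | intermediate
23 | (2S,3S,4S)-3-ethynyl-4-hydroxy-4-[(1S,5S,8S)-1-{[(4-methoxybenzyl)oxy]methyl}-2-oxabicyclo[3.2.1]oct-3-en-8-yl]-1-[(triethylsilyl)oxy]butan-2-yl (2S)-2-methylbutanoate | O[C@@H]([C@H](C#C)[C@H](OC(=O)[C@@H](C)CC)CO[Si](CC)(CC)CC)[C@@H]1[C@H]2CC[C@]1(COCc3ccc(OC)cc3)OC=C2 | intermediate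
24 | (1S)-1-[(2S,3S)-2-[(1S,5S,8S)-1-{[(4-methoxybenzyl)oxy]methyl}-2-oxabicyclo[3.2.1]oct-3-en-8-yl]-4-methylidene-5-oxooxolan-3-yl]-2-[(triethylsilyl)oxy]ethyl (2S)-2-methylbutanoate | C=C1C(=O)O[C@@H]([C@H]1[C@H](OC(=O)[C@@H](C)CC)CO[Si](CC)(CC)CC)[C@@H]1[C@H]2CC[C@]1(COCc3ccc(OC)cc3)OC=C2 | intermediate
25 | (1S)-1-[(2S,3S)-2-[(1S,5R,8S)-4-iodo-1-{[(4-methoxybenzyl)oxy]methyl}-2-oxabicyclo[3.2.1]oct-3-en-8-yl]-4-methylidene-5-oxooxolan-3-yl]-2-[(triethylsilyl)oxy]ethyl (2S)-2-methylbutanoate | C=C1C(=O)O[C@@H]([C@H]1[C@H](OC(=O)[C@@H](C)CC)CO[Si](CC)(CC)CC)[C@@H]1[C@H]2CC[C@]1(COCc3ccc(OC)cc3)OC=C2I | intermediate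
26 | (1S)-1-[(2S,3S)-2-[(1S,5R,8S)-4-iodo-1-{[(4-methoxybenzyl)oxy]methyl}-2-oxabicyclo[3.2.1]oct-3-en-8-yl]-4-methylidene-5-oxooxolan-3-yl]-2-oxoethyl (2S)-2-methylbutanoate | C=C1C(=O)O[C@@H]([C@H]1[C@H](OC(=O)[C@@H](C)CC)C=O)[C@@H]1[C@H]2CC[C@]1(COCc3ccc(OC)cc3)OC=C2I | intermediate
27 | (1αH,5αH,6βH,7αH)-9α-hydroxy-15-[(4-methoxybenzyl)oxy]-8β-[(2S)-2-methylbutanoyloxy]-4β,14-epoxyguaia-10(14),11(13)-dien-12,6α-olide | C=C1C(=O)O[C@H]2[C@H]1[C@H](OC(=O)[C@@H](C)CC)[C@@H](O)C1=CO[C@@]3(COCc4ccc(OC)cc4)CC[C@@H]1[C@@H]23 | intermediate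
28 | (1αH,5αH,6βH,7αH)-9α-acetoxy-15-[(4-methoxybenzyl)oxy]-8β-[(2S)-2-methylbutanoyloxy]-4β,14-epoxyguaia-10(14),11(13)-dien-12,6α-olide | C=C1C(=O)O[C@H]2[C@H]1[C@H](OC(=O)[C@@H](C)CC)[C@@H](OC(C)=O)C1=CO[C@@]3(COCc4ccc(OC)cc4)CC[C@@H]1[C@@H]23 | intermediate
29 | (1αH,5αH,6βH,7αH)-9α-acetoxy-15-hydroxy-8β-[(2S)-2-methylbutanoyloxy]-4β,14-epoxyguaia-10(14),11(13)-dien-12,6α-olide | C=C1C(=O)O[C@H]2[C@H]1[C@H](OC(=O)[C@@H](C)CC)[C@@H](OC(C)=O)C1=CO[C@@]3(CO)CC[C@@H]1[C@@H]23 | target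

**Step count**

Total: 21 steps. Longest linear sequence: 14 steps (steps 1–7, then 15–21).

**The three steps most likely to fail**

Step 15 (the proposed new coupling). Possible failures are allenyl-carbinol regioisomers, low diastereoselectivity, or Lewis-acid opening of the oxirane. The fallback uses known chemistry and sets out from epoxide 19. Copper-catalysed anti SN2′ borylation of the alkynyl oxirane (CuCl 5 mol %, Xantphos, NaOt-Bu, B2pin2, THF, 25 °C) gives the isolable allenylboronate (2S)-5-(4,4,5,5-tetramethyl-1,3,2-dioxaborolan-2-yl)-1-[(triethylsilyl)oxy]penta-3,4-dien-2-ol F1. This is heated with aldehyde 11 (toluene, 40 °C, then triethanolamine work-up) and adds without any metal through the closed six-membered propargylboration transition state, with the same stereochemical course. The route is rejoined at diol 22.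

Step 20 (ring closure). The most likely failure is the wrong C9 configuration; acyl migration is the second risk. The fallback sets out from aldehyde 26. The same CrCl2/NiCl2 closure is run with aqueous work-up instead of the anhydride quench, and the epimeric alcohol (1αH,5αH,6βH,7αH)-9β-hydroxy-15-[(4-methoxybenzyl)oxy]-8β-[(2S)-2-methylbutanoyloxy]-4β,14-epoxyguaia-10(14),11(13)-dien-12,6α-olide F2 is isolated. Dess–Martin periodinane (NaHCO3, CH2Cl2) gives the vinylogous ester (1αH,5αH,6βH,7αH)-15-[(4-methoxybenzyl)oxy]-8β-[(2S)-2-methylbutanoyloxy]-9-oxo-4β,14-epoxyguaia-10(14),11(13)-dien-12,6α-olide F3. Reagent-controlled reduction with (S)-2-methyl-CBS-oxazaborolidine and catecholborane (toluene, −78 °C) then sets C9 by hydride delivery instead of C–C bond formation and gives alcohol 27, here isolated. Ac2O/DMAP/pyridine returns to the route at acetate 28.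

Step 4 (asymmetric hydrogenation). The catalyst is proven on a 2-alkyl analogue, not on the silyloxymethyl enone. The fallback sets out from enone 5. Corey–Bakshi–Shibata reduction ((S)-2-methyl-CBS-oxazaborolidine, BH3·SMe2, THF, −20 °C) gives the allylic alcohol methyl 2-[(3R)-3-hydroxy-2-{[(triethylsilyl)oxy]methyl}cyclopent-1-en-1-yl]acetate F4. Hydroxyl-directed hydrogenation ([Ir(cod)(PCy3)(py)]PF6 5 mol %, H2 1 atm, CH2Cl2) delivers both hydrogens syn to the hydroxyl and gives methyl 2-[(1S,2S,3R)-3-hydroxy-2-{[(triethylsilyl)oxy]methyl}cyclopentyl]acetate F5. Dess–Martin oxidation returns to the route at ketone 6.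

Further compounds
F1 | step 15 | (2S)-5-(4,4,5,5-tetramethyl-1,3,2-dioxaborolan-2-yl)-1-[(triethylsilyl)oxy]penta-3,4-dien-2-ol (single allene axial isomer from anti SN2′ opening) | [H]C(B1OC(C)(C)C(C)(C)O1)=[C@]=C([H])[C@H](O)CO[Si](CC)(CC)CC
F2 | step 20 | (1αH,5αH,6βH,7αH)-9β-hydroxy-15-[(4-methoxybenzyl)oxy]-8β-[(2S)-2-methylbutanoyloxy]-4β,14-epoxyguaia-10(14),11(13)-dien-12,6α-olide | C=C1C(=O)O[C@H]2[C@H]1[C@H](OC(=O)[C@@H](C)CC)[C@H](O)C1=CO[C@@]3(COCc4ccc(OC)cc4)CC[C@@H]1[C@@H]23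
F3 | step 20 | (1αH,5αH,6βH,7αH)-15-[(4-methoxybenzyl)oxy]-8β-[(2S)-2-methylbutanoyloxy]-9-oxo-4β,14-epoxyguaia-10(14),11(13)-dien-12,6α-olide | C=C1C(=O)O[C@H]2[C@H]1[C@H](OC(=O)[C@@H](C)CC)C(=O)C1=CO[C@@]3(COCc4ccc(OC)cc4)CC[C@@H]1[C@@H]23
F4 | step 4 | methyl 2-[(3R)-3-hydroxy-2-{[(triethylsilyl)oxy]methyl}cyclopent-1-en-1-yl]acetate | COC(=O)CC1=C(CO[Si](CC)(CC)CC)[C@H](O)CC1
F5 | step 4 | methyl 2-[(1S,2S,3R)-3-hydroxy-2-{[(triethylsilyl)oxy]methyl}cyclopentyl]acetate | COC(=O)C[C@@H]1CC[C@@H](O)[C@@H]1CO[Si](CC)(CC)CC
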